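The numbers in the tables are calculated with constants of no real substance; the scatter is artificial.

Start with the easiest limit: the south flask, charged with 0.80 M of starting material, cannot hold more target than that. Yet the noon run stood at 36.5% target at 20.0 min and 36.5% at 30.0 min, with 63.1% of its starting material left, while the summer run, charged with less, had reached a higher 76.7%.

| flask | starting material | free catalyst | remark | time |
|---|---|---|---|---|
| summer | 0.11 M | 4 mM | run made earlier |  |
| noon | 1.2 M | 4 mM | run made earlier |  |
| south-east | 0.10 M | 4.0 mM |  | 40 min |
| west | 0.20 M | 4.0 mM |  | 40 min |
| east | 0.40 M | 4.0 mM |  | 40 min |
| south | 0.80 M | 4.0 mM |  | 40 min |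

- summer (time / min: target / %, starting material / %): 4.00: 29.7, 69.1; 10.0: 55.9, 43.1; 20.0: 71.7, 25.9; 30.0: 76.7, 20.0
- noon (time / min: target / %, starting material / %): 8.00: 31.6, 67.5; 15.0: 34.5, 64.4; 20.0: 36.5, 62.8; 30.0: 36.5, 63.1

(each reading ± 0.5 percentage points)

- [target] at the end for south-east, west, east, south, in this order
- the course of these numbers from the first flask to the last (rises all the way / rises, then falls / falls all the way / hardly changes / falls, then rises)

- "hardly changes" means that all values lie within two and a half points (for a concentration: within two and a half percent of the largest)

So the concentration to follow is free catalyst. I take target as formed at a rate first order in starting material and in free catalyst (pseudo-first-order while free catalyst holds steady), and free catalyst as lost at a rate first order in itself and in target. Dividing one rate by the other removes time: with c the charge, x the converted fraction and g(x) = −x − ln(1 − x), free catalyst falls in proportion to c·g(x). Noon's plateau reads B = 0.107 M, the kill budget, the value of c·g(x) at which, on this taking and with 4 mM of free catalyst charged, a flask stops.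

For south, g(x) lies between x squared over two and that divided by (1 − x), so with b = B/c = 0.134 the stop lies between x = 40.0% and 51.7%, which is 0.320 M to 0.414 M of target. Since g curves upward, one Newton step down from the top stays above the stop and lowers the ceiling to x = 44.5%, or 0.356 M. The floor assumes that south has stopped within 40 min, twice the time by which noon's plateau stood. With B held, both limits grow with c, so I expect the row to rise.

The forecast gives 0.08 M, 0.139 M, 0.224 M and 0.342 M, a course that rises all the way, and says of the flasks after the first: “The others are essentially dead by then.” Its south value lies inside my bracket.

The flasks give 0.0802 M, 0.139 M, 0.223 M and 0.343 M, a course that rises all the way, and south stands inside the bracket too.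

    starting material + free catalyst ⇌ catalyst intermediate (K = 0.380 M⁻¹, k = 3.30 M⁻¹ s⁻¹)
    catalyst intermediate → free catalyst + target (k = 1.20 s⁻¹)
    free catalyst + target → spent catalyst (k = 0.0150 M⁻¹ s⁻¹)

South's simulated target gives c·g(x) = 0.105 M, and east's, at 400 min, gives 0.103 M, to set beside noon's 0.107 M. In south-east at 6.04 min, free catalyst has a half-life of 19 min by its path with target to spent catalyst, shorter than the 40 min allowed, and at 40.0 min free catalyst stands at 10.3% of its charge, with 16.2% of the starting material left.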